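Slowness can pass for a ceiling, and two of us read the summer run differently: in its last hour free monomer gains just 1.9 percentage points of the charge.

in all of them: solid monomer 0.25 M

| charge | pre-initiator | remark | time |
|---|---|---|---|
| summer | 0.12 mol% | run made earlier |  |
| winter | 0.5 mol% | run made earlier |  |
| flask | 0.25 mol% |  | 6.0 h |

- summer (time / h: solid monomer / %, free monomer / %, monomer in chains / %): 1.33: 90.6, 9.6, 0.8; 2.50: 85.1, 16.9, 0.3; 4.00: 77.7, 21.9, 0.9; 5.00: 75.0, 25.0, 0.3; 6.00: 72.5, 26.9, 1.4
- winter (time / h: solid monomer / %, free monomer / %, monomer in chains / %): 0.500: 96.7, 4.0, 0.2; 0.833: 94.4, 5.8, 0; 1.50: 89.6, 9.7, 0; 3.00: 81.4, 17.2, 1.1; 6.00: 71.2, 23.6, 5.0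

(readings scatter by 0.5 percentage points)

- as a solid, counted per litre of solution: solid monomer
- at the start none of the solid monomer is in solution

- concentration of solid monomer at 6.0 h, in M
- concentration of free monomer at 6.0 h, in M
- concentration of monomer in chains at 6.0 h, in M

The first speaker says free monomer has reached its ceiling, the solubility, near summer's 26.9 %. Chains are then refilled from the solid, so with winter's chains scaled by loading to 2.50 %, the flask's solid monomer ends at 70.6 %.

I say the dissolving is merely slow. Take the dissolved part in summer as the mean of solid lost and free monomer: 15.9 % at 2.50 h and 25.0 % at 5.00 h. If the gap to a ceiling halves in equal times, doubling the time multiplies the dissolved part by one plus the fraction of the gap left, here 0.572. That gives 3.11 h for the time in which the gap halves, the dissolving half-life, and a ceiling read at 37.2 %. The flask's 6.0 h is 1.93 half-lives, so I put its solid monomer at 72.6 %, with chains taken from free monomer. Winter's readings at that time lean my way: against summer, free monomer is 3.3 points lower and solid monomer 1.3 points lower.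

The forecast sides with me, saying “Dissolution barely depends on loading”, and gives 0.18 M, 0.064 M and 0.0058 M.

The flask gives 0.180 M, 0.0630 M and 0.00675 M, which is 72.1 %, 25.2 % and 2.70 % of the charge.

    free monomer + living end → monomer in chains + living end, rate k1*[living end]*[free monomer] (k = 250 /M/h)
    solid monomer ⇌ free monomer, rate k2*(cs2 - [free monomer]) while solid is left; crystals form when [free monomer] > cs2 (solubility = 0.0950 M, k = 0.210 /h)
    free monomer + initiator → living end + monomer in chains (k = 36.0 /M/h)
    pre-initiator ⇌ initiator (K = 1.10, k = 0.0670 /h)

The solid stands with the slow view, and free monomer is still made 2.26 times as fast as it is used up, though the forecast's chains are low by a factor 1.16. The first speaker's level free monomer, with the solid feeding the chains, does show up later in this flask, yet not at a ceiling: the solubility is 38.0 % of the charge, more than the free monomer held at 25.0 h. Left until 25 h, the same flask stands at 8.04 of the half-lives I read from the summer run. A gap of 13 points under the read ceiling, held from 6.0 h on, reckons 54 points of solid dissolved, and the flask lost 46 points. Free monomer reads 24.4 % against 25.2 % earlier, while solid monomer is down to 26.0 %.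

All runs stem from a simulated flask with made-up constants, and the scatter is random.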